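**Plan**

1. The target is (5'S)-4,5'-retro-β,β-carotene. Carotenoid locants are used: ring A (the cyclohexene) is C-1 to C-6 with the ring methyl on C-5, and primed locants belong to the half ending in ring B, whose stereocentre is C-5'. The retrosynthesis cuts C-15–C-15' (Stille), then C-10=C-11 and C-10'=C-11' (Horner–Wadsworth–Emmons, one C6 stannyl phosphonate for both halves), then C-8=C-9 and C-8'=C-9' (Wittig), down to two ring-bearing C11 enals.
2. Ring A is not made as a six-membered ring. Its C-6 carries the exocyclic C-6=C-7 bond and lies between the quaternary C-1 and the sp2 carbon C-5. With C-5 read as a ketone, ring A is a 2-alkylidenecyclohexanone, the semipinacol product of a 1-alkynyl-2,2-dimethylcyclopentanol (ring C-1–C-2–C-3–C-4–C-5) in which C-1 shifts from C-5 to the alkyne carbon C-6. The C-5 methyl and the C-4=C-5 bond come back through an enol triflate.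
3. Forward, ring A half: propiolate addition to 2,2-dimethylcyclopentanone, gold-triggered ring enlargement to the cyclohexanone with the exocyclic enoate, triflation and methylation, reduction, then oxidation and Wittig to the C14 trienal.
4. Forward, ring B half: the preformed cyclohexanone is methylated as its RAMP hydrazone, then vinyl addition, oxidative 1,3-transposition and Wittig give the C14 trienal. Each trienal is extended to a C20 tetraenylstannane (sodium anion of the phosphonate for the ring A half, the less basic lithium anion for the epimerisable ring B half), the ring B one is converted into the iodide, and the halves are joined at C-15–C-15'.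
5. Stereochemistry: C-5' (S) comes from auxiliary-controlled methylation of the RAMP hydrazone. The C-6=C-7 geometry comes from anti addition of the migrating carbon and gold, and C-6'=C-7' from the [3,3] shift (chain away from CMe2). The chain double bonds are E from the stabilised ylide, the phosphonate anions and syn-hydrostannation.

Key step: step 2

**Route**

Step 1
Reactants: 1 2,2-dimethylcyclopentan-1-one; 2 ethyl prop-2-ynoate (ethyl propiolate)
Product: 4 ethyl 3-(1-hydroxy-2,2-dimethylcyclopentyl)prop-2-ynoate (racemic), via lithium ethyl propiolate 3 (not isolated)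
Conditions: 2, n-BuLi, THF, −78 °C; then 1, −78 °C; then H2O
Reagents that add atoms: none
Why: 1,2-addition of a lithium acetylide to a ketone, in which the ester-stabilised acetylide kept at −78 °C should add faster than it enolises the hindered ketone, and the new carbinol centre is erased in step 2 so its configuration does not matter.

Step 2
Reactants: 4 ethyl 3-(1-hydroxy-2,2-dimethylcyclopentyl)prop-2-ynoate
Product: 5 ethyl (2E)-2-(2,2-dimethyl-6-oxocyclohexylidene)acetate
Conditions: [(4-CF3C6H4)3P]AuCl (5 mol %), AgSbF6 (5 mol %), 4 Å molecular sieves, (CH2Cl)2, 23 to 60 °C, dark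
Reagents that add atoms: none
Why: Proposed new method: the cationic monovalent gold complex binds the ynoate, whose β-carbon (C-6) is the electrophilic one, and the C-5–C-1 bond of the cyclopentanol, anti to gold, shifts to C-6 while the carbinol oxygen becomes the C-5 carbonyl (semipinacol 1,2-alkyl shift); the α-aurated enoate is then protodeaurated by the proton just released. The closest known reaction type is the ring expansion of 1-alkynylcyclobutanols and 1-alkynylcyclopropanols to 2-alkylidenecycloalkanones under the same kind of catalyst; here it is asked of an unstrained cyclopentanol, so the driving force is not ring strain but the C=O bond and conjugated enoate gained from an alkyne, together with relief of the crowded C(OH)–CMe2 junction. The six-membered ring is not closed by a cyclisation but arises by one-carbon enlargement of the five-membered ring through this 1,2-shift. No stereocentre is formed and the racemic carbinol centre is erased; the C-6=C-7 geometry should follow from anti addition of the migrating carbon and gold, which puts the ester cis to CMe2 as the target requires. Two selectivities are needed: migration of the quaternary CMe2 carbon and not of the ring CH2, secured by the higher migratory aptitude of the more substituted carbon, and ring enlargement in preference to Meyer–Schuster rearrangement or hydration, secured by the ynoate polarisation (oxygen attack would have to occur at the α-carbon) and by dry conditions.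

Step 3
Reactants: 5 ethyl (2E)-2-(2,2-dimethyl-6-oxocyclohexylidene)acetate
Product: 7 ethyl (2E)-2-[6,6-dimethyl-2-(trifluoromethanesulfonyloxy)cyclohex-2-en-1-ylidene]acetate, via potassium dienolate 6 (not isolated)
Conditions: KN(SiMe3)2, THF, −78 °C; then PhNTf2, −78 to 0 °C
Reagents that add atoms: N-phenylbis(trifluoromethanesulfonimide), O=S(=O)(N(c1ccccc1)S(=O)(=O)C(F)(F)F)C(F)(F)F
Why: enol triflate formation, in which the only enolisable position of 5 is the ring CH2 next to the ketone (C-4), so O-sulfonylation of the cross-conjugated enolate should fix the C-4=C-5 double bond.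

Step 4
Reactants: 7 ethyl (2E)-2-[6,6-dimethyl-2-(trifluoromethanesulfonyloxy)cyclohex-2-en-1-ylidene]acetate
Product: 8 ethyl (2E)-2-(2,6,6-trimethylcyclohex-2-en-1-ylidene)acetate
Conditions: MeZnCl, Pd(PPh3)4 (5 mol %), THF, 50 °C
Reagents that add atoms: methylzinc chloride, C[Zn]Cl
Why: Negishi cross-coupling of an alkenyl triflate with a methylzinc reagent, which tolerates the ester and should keep the geometry of the exocyclic double bond.

Step 5
Reactants: 8 ethyl (2E)-2-(2,6,6-trimethylcyclohex-2-en-1-ylidene)acetate
Product: 9 (2E)-2-(2,6,6-trimethylcyclohex-2-en-1-ylidene)ethan-1-ol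
Conditions: i-Bu2AlH (2.2 equiv), CH2Cl2, −78 °C; then H2O
Reagents that add atoms: none
Why: 1,2-reduction of a conjugated ester to the allylic alcohol with i-Bu2AlH, which should leave the diene untouched.

Step 6
Reactants: 9 (2E)-2-(2,6,6-trimethylcyclohex-2-en-1-ylidene)ethan-1-ol; 10 2-(triphenyl-λ5-phosphanylidene)propanal
Product: 12 (2E,4E)-2-methyl-4-(2,6,6-trimethylcyclohex-2-en-1-ylidene)but-2-enal, via C11 dienal 11 (not isolated)
Conditions: MnO2, CH2Cl2, 23 °C; filter; then 10, toluene, 90 °C
Reagents that add atoms: none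
Why: allylic oxidation with MnO2 followed by Wittig olefination with a formyl-stabilised ylide, which should give the E trisubstituted C-8=C-9 bond and stop after one homologation because the α-methyl enal formed is much less reactive than 11.

Step 7
Reactants: 13 2,2-dimethylcyclohexan-1-one; 14 RAMP, (2R)-2-(methoxymethyl)pyrrolidin-1-amine
Product: 15 (2R)-N-[(E)-2,2-dimethylcyclohexylidene]-2-(methoxymethyl)pyrrolidin-1-amine
Conditions: p-TsOH (cat.), cyclohexane, reflux, water separator
Reagents that add atoms: none
Why: hydrazone condensation, in which the amino nitrogen should settle anti to the CMe2 side, the geometry needed for the directed deprotonation of step 8.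

Step 8
Reactants: 15 (2R)-N-[(E)-2,2-dimethylcyclohexylidene]-2-(methoxymethyl)pyrrolidin-1-amine
Product: 17 (2R)-2-(methoxymethyl)-N-[(E,6S)-2,2,6-trimethylcyclohexylidene]pyrrolidin-1-amine, via lithium azaenolate 16 (not isolated)
Conditions: LiN(i-Pr)2, THF, 0 °C; then MeI, −100 to −78 °C
Reagents that add atoms: iodomethane, CI
Why: RAMP-hydrazone α-alkylation, in which the chelated lithium azaenolate is methylated on the face left open by the methoxymethyl arm, which should set C-5' as S (the mirror-image auxiliary leads to the R series, as in the known formation of (R)-2-methylcyclohexanone from the SAMP hydrazone).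

Step 9
Reactants: 17 (2R)-2-(methoxymethyl)-N-[(E,6S)-2,2,6-trimethylcyclohexylidene]pyrrolidin-1-amine
Product: 18 (6S)-2,2,6-trimethylcyclohexan-1-one
Conditions: O3, CH2Cl2, −78 °C; N2 purge
Reagents that add atoms: ozone, [O-][O+]=O
Why: oxidative cleavage of the hydrazone C=N bond at −78 °C under non-enolising conditions, so the α-stereocentre should be kept.

Step 10
Reactants: 18 (6S)-2,2,6-trimethylcyclohexan-1-one
Product: 19 (6S)-1-ethenyl-2,2,6-trimethylcyclohexan-1-ol (mixture of C-1 epimers)
Conditions: CH2=CHMgBr, THF, 0 to 23 °C; then H2O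
Reagents that add atoms: vinylmagnesium bromide, C=C[Mg]Br
Why: Grignard 1,2-addition to the hindered ketone, in which any ketone that is enolised instead is only recovered and the configuration of the new carbinol centre does not matter because this carbon becomes sp2 in step 11.

Step 11
Reactants: 19 (6S)-1-ethenyl-2,2,6-trimethylcyclohexan-1-ol
Product: 20 (2E)-2-[(6S)-2,2,6-trimethylcyclohexylidene]acetaldehyde
Conditions: pyridinium chlorochromate (C5H5NH)[CrO3Cl], 4 Å molecular sieves, CH2Cl2, 23 °C
Reagents that add atoms: pyridinium chlorochromate, [O-][Cr](=O)(=O)Cl.c1cc[nH+]cc1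
Why: Babler–Dauben oxidative 1,3-transposition, in which the chromate ester of the tertiary allylic alcohol undergoes a [3,3] shift and the primary chromate is oxidised to the enal, so the aldehyde carbon should end on the less hindered side cis to CHMe (E) while C-5' stays untouched because no cation or enol is formed next to it.

Step 12
Reactants: 20 (2E)-2-[(6S)-2,2,6-trimethylcyclohexylidene]acetaldehyde; 10 2-(triphenyl-λ5-phosphanylidene)propanal
Product: 21 (2E,4E)-2-methyl-4-[(6S)-2,2,6-trimethylcyclohexylidene]but-2-enal
Conditions: toluene, 90 °C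
Reagents that add atoms: none
Why: Wittig olefination with the formyl-stabilised ylide, which should be E-selective for the trisubstituted C-8'=C-9' bond under neutral conditions that cannot epimerise C-5'.

Step 13
Reactants: 22 (2E)-3-methylpent-2-en-4-yn-1-ol
Product: 23 (2E,4E)-3-methyl-5-(tributylstannyl)penta-2,4-dien-1-ol
Conditions: Bu3SnH, PdCl2(PPh3)2 (2 mol %), THF, 0 °C
Reagents that add atoms: tributyltin hydride, CCCC[SnH](CCCC)CCCC
Why: palladium-catalysed syn-hydrostannation of the terminal alkyne, which should place tin on the terminal carbon and give the E alkenylstannane.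

Step 14
Reactants: 23 (2E,4E)-3-methyl-5-(tributylstannyl)penta-2,4-dien-1-ol
Product: 24 tributyl[(1E,3E)-5-bromo-3-methylpenta-1,3-dien-1-yl]stannane
Conditions: CBr4, PPh3, 2,6-lutidine, CH2Cl2, −20 °C
Reagents that add atoms: tetrabromomethane, BrC(Br)(Br)Br
Why: Appel bromination of the primary allylic alcohol under buffered conditions that should avoid protodestannylation.

Step 15
Reactants: 24 tributyl[(1E,3E)-5-bromo-3-methylpenta-1,3-dien-1-yl]stannane
Product: 25 diethyl [(2E,4E)-3-methyl-5-(tributylstannyl)penta-2,4-dien-1-yl]phosphonate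
Conditions: P(OEt)3, neat, 90 °C
Reagents that add atoms: triethyl phosphite, CCOP(OCC)OCC
Why: Michaelis–Arbuzov reaction of the primary allylic bromide at its unhindered CH2, with loss of bromoethane.

Step 16
Reactants: 12 (2E,4E)-2-methyl-4-(2,6,6-trimethylcyclohex-2-en-1-ylidene)but-2-enal; 25 diethyl [(2E,4E)-3-methyl-5-(tributylstannyl)penta-2,4-dien-1-yl]phosphonate
Product: 27 tributyl[(1E,3E,5E,7E,9E)-3,7-dimethyl-9-(2,6,6-trimethylcyclohex-2-en-1-ylidene)nona-1,3,5,7-tetraen-1-yl]stannane, via sodium phosphonate anion 26 (not isolated)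
Conditions: 25, NaN(SiMe3)2, THF, −78 °C; then 12, −78 to 0 °C, dark
Reagents that add atoms: none
Why: Horner–Wadsworth–Emmons olefination of the trienal with the sodium salt of the allylic phosphonate anion, which should be E-selective for the disubstituted C-10=C-11 bond and leave the alkenylstannane intact.

Step 17
Reactants: 21 (2E,4E)-2-methyl-4-[(6S)-2,2,6-trimethylcyclohexylidene]but-2-enal; 25 diethyl [(2E,4E)-3-methyl-5-(tributylstannyl)penta-2,4-dien-1-yl]phosphonate
Product: 29 tributyl[(1E,3E,5E,7E,9E)-3,7-dimethyl-9-[(6S)-2,2,6-trimethylcyclohexylidene]nona-1,3,5,7-tetraen-1-yl]stannane, via lithium phosphonate anion 28 (not isolated)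
Conditions: 25, LiN(SiMe3)2, THF, −78 °C; then 21, −78 to 23 °C, dark
Reagents that add atoms: none
Why: Horner–Wadsworth–Emmons olefination for the C-10'=C-11' bond, run here with the lithium salt of the phosphonate anion, whose tighter ion pair is the weaker base, so that the preformed anion without excess amide should add to the aldehyde faster than it can deprotonate the remote C-5', and the oxyanion adduct should collapse to the E alkene on warming.

Step 18
Reactants: 29 tributyl[(1E,3E,5E,7E,9E)-3,7-dimethyl-9-[(6S)-2,2,6-trimethylcyclohexylidene]nona-1,3,5,7-tetraen-1-yl]stannane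
Product: 30 (1E,3E,5E,7E,9E)-1-iodo-3,7-dimethyl-9-[(6S)-2,2,6-trimethylcyclohexylidene]nona-1,3,5,7-tetraene
Conditions: I2, CH2Cl2, −78 to 0 °C, dark
Reagents that add atoms: iodine, II
Why: iododestannylation with retention of the E geometry, which at −78 °C should be faster than addition of iodine to the polyene.

Step 19
Reactants: 27 tributyl[(1E,3E,5E,7E,9E)-3,7-dimethyl-9-(2,6,6-trimethylcyclohex-2-en-1-ylidene)nona-1,3,5,7-tetraen-1-yl]stannane; 30 (1E,3E,5E,7E,9E)-1-iodo-3,7-dimethyl-9-[(6S)-2,2,6-trimethylcyclohexylidene]nona-1,3,5,7-tetraene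
Product: 31 (5'S)-4,5'-retro-β,β-carotene (all-E)
Conditions: Pd2(dba)3 (5 mol %), AsPh3 (40 mol %), N-methylpyrrolidone, 23 to 40 °C, argon, dark
Reagents that add atoms: none
Why: Stille coupling of an alkenylstannane with an alkenyl iodide on zerovalent palladium, which should form the C-15–C-15' single bond between the two dienes with retention of both geometries under neutral, mild conditions.

**Compound list**

1 | 2,2-dimethylcyclopentan-1-one | CC1(C)CCCC1=O | starting material
2 | ethyl prop-2-ynoate (ethyl propiolate) | CCOC(=O)C#C | starting material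
3 | lithium ethyl propiolate (ethyl 3-lithioprop-2-ynoate) | [Li]C#CC(=O)OCC | intermediate
4 | ethyl 3-(1-hydroxy-2,2-dimethylcyclopentyl)prop-2-ynoate (racemic) | CCOC(=O)C#CC1(O)CCCC1(C)C | intermediate
5 | ethyl (2E)-2-(2,2-dimethyl-6-oxocyclohexylidene)acetate | CCOC(=O)/C=C1/C(=O)CCCC1(C)C | intermediate
6 | potassium dienolate of 5 | [K+].CCOC(=O)/C=C1/C([O-])=CCCC1(C)C | intermediate
7 | ethyl (2E)-2-[6,6-dimethyl-2-(trifluoromethanesulfonyloxy)cyclohex-2-en-1-ylidene]acetate | CCOC(=O)/C=C1/C(OS(=O)(=O)C(F)(F)F)=CCCC1(C)C | intermediate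
8 | ethyl (2E)-2-(2,6,6-trimethylcyclohex-2-en-1-ylidene)acetate | CCOC(=O)/C=C1/C(C)=CCCC1(C)C | intermediate
9 | (2E)-2-(2,6,6-trimethylcyclohex-2-en-1-ylidene)ethan-1-ol | OC/C=C1/C(C)=CCCC1(C)C | intermediate
10 | 2-(triphenyl-λ5-phosphanylidene)propanal | CC(C=O)=P(c1ccccc1)(c1ccccc1)c1ccccc1 | starting material
11 | C11 dienal, (2E)-2-(2,6,6-trimethylcyclohex-2-en-1-ylidene)acetaldehyde | O=C/C=C1/C(C)=CCCC1(C)C | intermediate
12 | (2E,4E)-2-methyl-4-(2,6,6-trimethylcyclohex-2-en-1-ylidene)but-2-enal | CC1=CCCC(C)(C)\C1=C/C=C(C)/C=O | intermediate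
13 | 2,2-dimethylcyclohexan-1-one | CC1(C)CCCCC1=O | starting material
14 | RAMP, (2R)-2-(methoxymethyl)pyrrolidin-1-amine | COC[C@H]1CCCN1N | starting material
15 | (2R)-N-[(E)-2,2-dimethylcyclohexylidene]-2-(methoxymethyl)pyrrolidin-1-amine | COC[C@H]1CCCN1/N=C2\CCCCC2(C)C | intermediate
16 | lithium azaenolate of 15 | [Li+].COC[C@H]1CCCN1[N-]C2=CCCCC2(C)C | intermediate
17 | (2R)-2-(methoxymethyl)-N-[(E,6S)-2,2,6-trimethylcyclohexylidene]pyrrolidin-1-amine | COC[C@H]1CCCN1/N=C2\[C@@H](C)CCCC2(C)C | intermediate
18 | (6S)-2,2,6-trimethylcyclohexan-1-one | O=C1[C@@H](C)CCCC1(C)C | intermediate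
19 | (6S)-1-ethenyl-2,2,6-trimethylcyclohexan-1-ol (C-1 epimers) | C=CC1(O)[C@@H](C)CCCC1(C)C | intermediate
20 | (2E)-2-[(6S)-2,2,6-trimethylcyclohexylidene]acetaldehyde | O=C/C=C1\[C@@H](C)CCCC1(C)C | intermediate
21 | (2E,4E)-2-methyl-4-[(6S)-2,2,6-trimethylcyclohexylidene]but-2-enal | O=C/C(C)=C/C=C1\[C@@H](C)CCCC1(C)C | intermediate
22 | (2E)-3-methylpent-2-en-4-yn-1-ol | OC/C=C(C)/C#C | starting material
23 | (2E,4E)-3-methyl-5-(tributylstannyl)penta-2,4-dien-1-ol | OC/C=C(C)/C=C/[Sn](CCCC)(CCCC)CCCC | intermediate
24 | tributyl[(1E,3E)-5-bromo-3-methylpenta-1,3-dien-1-yl]stannane | BrC/C=C(C)/C=C/[Sn](CCCC)(CCCC)CCCC | intermediate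
25 | diethyl [(2E,4E)-3-methyl-5-(tributylstannyl)penta-2,4-dien-1-yl]phosphonate | CCOP(=O)(OCC)C/C=C(C)/C=C/[Sn](CCCC)(CCCC)CCCC | intermediate
26 | sodium salt of the α-carbanion of 25 (sodium phosphonate anion) | [Na+].CCOP(=O)(OCC)[CH-]/C=C(C)/C=C/[Sn](CCCC)(CCCC)CCCC | intermediate
27 | tributyl[(1E,3E,5E,7E,9E)-3,7-dimethyl-9-(2,6,6-trimethylcyclohex-2-en-1-ylidene)nona-1,3,5,7-tetraen-1-yl]stannane | CC1=CCCC(C)(C)\C1=C/C=C(C)/C=C/C=C(C)/C=C/[Sn](CCCC)(CCCC)CCCC | intermediate
28 | lithium salt of the α-carbanion of 25 (lithium phosphonate anion) | [Li+].CCOP(=O)(OCC)[CH-]/C=C(C)/C=C/[Sn](CCCC)(CCCC)CCCC | intermediate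
29 | tributyl[(1E,3E,5E,7E,9E)-3,7-dimethyl-9-[(6S)-2,2,6-trimethylcyclohexylidene]nona-1,3,5,7-tetraen-1-yl]stannane | CCCC[Sn](CCCC)(CCCC)/C=C/C(C)=C/C=C/C(C)=C/C=C1\[C@@H](C)CCCC1(C)C | intermediate
30 | (1E,3E,5E,7E,9E)-1-iodo-3,7-dimethyl-9-[(6S)-2,2,6-trimethylcyclohexylidene]nona-1,3,5,7-tetraene | I/C=C/C(C)=C/C=C/C(C)=C/C=C1\[C@@H](C)CCCC1(C)C | intermediate
31 | (5'S)-4,5'-retro-β,β-carotene (all-E) | CC1=CCCC(C)(C)\C1=C/C=C(C)/C=C/C=C(C)/C=C/C=C/C(C)=C/C=C/C(C)=C/C=C1\[C@@H](C)CCCC1(C)C | target

**Count**

Total steps: 19. Longest linear sequence: 9 steps (steps 7 to 12, then 17, 18 and 19).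

**Steps most likely to fail**

1. Step 2 (Proposed new method). Without ring strain the 1,2-shift may be slower than hydration of the gold-bound alkyne by traces of water, or the keto ester product may bind and deactivate the catalyst so that conversion stalls. The fallback uses known chemistry and still makes ring A by enlargement of the five-membered ring, here through a bicyclo[3.1.0]hexane. It sets out from 1 and comes back to the route at 8. Compound 1 is converted with LiN(i-Pr)2 and PhNTf2 into 5,5-dimethylcyclopent-1-en-1-yl trifluoromethanesulfonate F1. Coupling of this triflate with BrZnCH2CO2Et under Pd(PPh3)4 gives ethyl 2-(5,5-dimethylcyclopent-1-en-1-yl)acetate F2. Dibromocarbene from PhHgCBr3 (benzene, 80 °C) adds to the ring double bond and gives ethyl 2-(6,6-dibromo-2,2-dimethylbicyclo[3.1.0]hexan-1-yl)acetate F3. Heating with DBU in toluene opens the cyclopropane in a disrotatory way to the 2-bromocyclohexenyl cation and removes HBr across C-6/C-7, which gives ethyl (2E)-2-(2-bromo-6,6-dimethylcyclohex-2-en-1-ylidene)acetate F4. Methylation of the alkenyl bromide with MeZnCl and Pd(PPh3)4, as in step 4, then gives 8.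

2. Step 11. Chromate ester formation at the carbinol flanked by CMe2 and CHMe may be slow, so that acid-promoted dehydration to the diene and unselective formation of the exocyclic double bond compete with the [3,3] shift. The fallback sets out from 18 and comes back at 20. Addition of (Z)-2-ethoxyvinyllithium (from (Z)-tributyl(2-ethoxyethenyl)stannane and n-BuLi, THF, −78 °C) to 18 gives (6S)-1-[(Z)-2-ethoxyethenyl]-2,2,6-trimethylcyclohexan-1-ol F5. Brief treatment with dilute aqueous HCl in THF at 0 °C then hydrolyses the enol ether with allylic transposition and loss of ethanol to give 20.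

3. Step 19. Transmetalation between two electron-rich tetraenyl partners may be slow, with homocoupling, protodestannylation and E/Z scrambling of the light- and acid-sensitive polyenes taking over. The fallback sets out from 30 (with 25) and comes back at 31. The iodide 30 is coupled under the same Stille conditions with the small and robust stannane 25 to give diethyl [(2E,4E,6E,8E,10E,12E,14E)-3,8,12-trimethyl-14-[(6S)-2,2,6-trimethylcyclohexylidene]tetradeca-2,4,6,8,10,12-hexaen-1-yl]phosphonate F6. Its sodium anion (NaN(SiMe3)2, THF, −78 °C) is then condensed with the trienal 12 in a Horner–Wadsworth–Emmons reaction, so that the last bond formed is C-10=C-11 and 31 results.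

**Further compounds**

F1 | step 2 | 5,5-dimethylcyclopent-1-en-1-yl trifluoromethanesulfonate | CC1(C)CCC=C1OS(=O)(=O)C(F)(F)F
F2 | step 2 | ethyl 2-(5,5-dimethylcyclopent-1-en-1-yl)acetate | CCOC(=O)CC1=CCCC1(C)C
F3 | step 2 | ethyl 2-(6,6-dibromo-2,2-dimethylbicyclo[3.1.0]hexan-1-yl)acetate (racemic) | CCOC(=O)CC12C(CCC1(C)C)C2(Br)Br
F4 | step 2 | ethyl (2E)-2-(2-bromo-6,6-dimethylcyclohex-2-en-1-ylidene)acetate | CCOC(=O)/C=C1/C(Br)=CCCC1(C)C
F5 | step 11 | (6S)-1-[(Z)-2-ethoxyethenyl]-2,2,6-trimethylcyclohexan-1-ol | CCO/C=C\C1(O)[C@@H](C)CCCC1(C)C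
F6 | step 19 | diethyl [(2E,4E,6E,8E,10E,12E,14E)-3,8,12-trimethyl-14-[(6S)-2,2,6-trimethylcyclohexylidene]tetradeca-2,4,6,8,10,12-hexaen-1-yl]phosphonate | CCOP(=O)(OCC)C/C=C(C)/C=C/C=C/C(C)=C/C=C/C(C)=C/C=C1\[C@@H](C)CCCC1(C)C
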